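**Plan**

1. Quinone numbering used here: C1 is the carbonyl between the two methoxy carbons C2 and C6, C3 carries the side chain, C4 is the second carbonyl, C5 is the ring CH. The retrosynthesis first removes the C1 oxygen, giving a 2-alkyl-3,5-dimethoxyphenol with OH on C4 and a free para C1–H. It then cuts the benzene ring at C5–C6 and C1–C2, which releases C6–C1 as methoxyacetylene and leaves C2, C5, C4, C3 as a 3-alkoxy-4-alkylcyclobutenone.
2. The cyclobutenone is cut into an alkylketene (from 5-aryl-5-oxopentanoyl chloride) and isopropoxyacetylene; the keto acid comes from veratrole and glutaric anhydride.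
3. Enabling feature: oxygen sits on alternate ring carbons C2, C4, C6, with C5–H between C4 and C6. This meta pattern is what an ynol ether leaves when its oxygen-bearing carbon bonds to the α-carbon of a ketene. Two such unions supply three of the four ring oxygens. The isopropyl/methyl difference tells the C4 oxygen (to become carbonyl) from the C2 oxygen (to stay a methyl ether).
4. Forward order: side chain by Friedel–Crafts acylation, four-membered ring by ketene–ynol ether [2+2], six-membered ring by benzannulation, then O-methylation, de-isopropylation and phenol-to-quinone oxidation.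
5. Stereochemistry: the target has no stereocentre; the single centre of the cyclobutenone is racemic and is erased on aromatisation.

Key step: step 6

Remark: methoxyacetylene and isopropoxyacetylene are treated as not purchasable and are prepared (steps 3 and 5); both are handled as cold, assayed solutions.

**Route**

Step 1
Reactants: 1 1,2-dimethoxybenzene (veratrole); 2 glutaric anhydride
Product: 3 5-(3,4-dimethoxyphenyl)-5-oxopentanoic acid
Conditions: AlCl3 (2.2 equiv), CH2Cl2, 0 °C to rt; then ice/aq. HCl
Reagents that add atoms: none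
Why: Friedel–Crafts acylation, in which the acylium species from the anhydride and AlCl3 should attack veratrole para to one methoxy group (the only unhindered activated position) to give the 3,4-dimethoxyphenyl ketone with the free acid at the chain end.

Step 2
Reactants: 3 5-(3,4-dimethoxyphenyl)-5-oxopentanoic acid
Product: 4 5-(3,4-dimethoxyphenyl)-5-oxopentanoyl chloride
Conditions: (COCl)2 (1.3 equiv), cat. DMF, CH2Cl2, 0 °C to rt; evaporated and used at once
Reagents that add atoms: oxalyl chloride, O=C(Cl)C(Cl)=O
Why: Standard DMF-catalysed acid chloride formation, which 4-aroylbutyric acids of this type undergo to give open-chain acid chlorides.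

Step 3
Reactants: 5 propan-2-ol; 6 trichloroethylene
Product: 9 isopropoxyacetylene, via dichlorovinyl ether 7 (not isolated), via lithium acetylide 8 (not isolated)
Conditions: KH (1.2 equiv), THF, 0 °C; 6, −50 °C to rt; n-BuLi (2.3 equiv), −78 to −40 °C; MeOH (1 equiv), −78 °C; aqueous wash, distilled and used as an assayed THF solution
Reagents that add atoms: none
Why: Dichlorovinyl ether route to ynol ethers, in which the alkoxide replaces one vinylic chloride of trichloroethylene by an elimination–addition sequence, n-BuLi then effects β-elimination and chlorine–lithium exchange to the lithium alkoxyacetylide, and protonation gives the terminal ynol ether.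

Step 4
Reactants: 4 5-(3,4-dimethoxyphenyl)-5-oxopentanoyl chloride; 9 isopropoxyacetylene
Product: 11 racemic 4-[3-(3,4-dimethoxyphenyl)-3-oxopropyl]-3-isopropoxycyclobut-2-en-1-one, via alkylketene 10 (not isolated)
Conditions: Et3N (1.5 equiv), 9 (3 equiv), Et2O/THF, 0 °C to rt, 4 added over 4 h
Reagents that add atoms: none
Why: Dehydrochlorination should give the alkylketene, which undergoes the regiospecific thermal ketene–alkoxyacetylene [2+2] cycloaddition (alkyne CH terminus to the ketene carbonyl carbon) to the 3-alkoxy-4-alkylcyclobutenone; the new C4 centre is racemic and is lost in step 6.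

Step 5
Reactants: 12 2-chloro-1,1-dimethoxyethane
Product: 14 methoxyacetylene, via sodium acetylide 13 (not isolated)
Conditions: NaNH2 (3.2 equiv), liq. NH3, −33 °C; NH3 evaporated; cold sat. aq. NaCl, −20 °C; distilled into toluene at −78 °C
Reagents that add atoms: none
Why: Standard alkoxyacetylene preparation, in which NaNH2 removes HCl and methanol from the chloroacetal to give the sodium alkoxyacetylide, which is protonated on aqueous work-up.

Step 6
Reactants: 11 racemic 4-[3-(3,4-dimethoxyphenyl)-3-oxopropyl]-3-isopropoxycyclobut-2-en-1-one; 14 methoxyacetylene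
Product: 19 1-(3,4-dimethoxyphenyl)-3-(2-hydroxy-6-isopropoxy-4-methoxyphenyl)propan-1-one, via vinylketene 15 (not isolated), via alkenylcyclobutenone 16 (not isolated), via dienylketene 17 (not isolated), via cyclohexadienone 18 (not isolated)
Conditions: 14 (4 equiv), toluene, sealed tube, 110 °C, then 135 °C if 16 persists; then K2CO3, MeOH, rt
Reagents that add atoms: none
Why: Heating should open 11 by 4π electrocyclic cleavage of its C1–C4 bond (4-alkyl group turning outward) to vinylketene 15, whose ketene C=C adds methoxyacetylene in a regiospecific [2+2] cycloaddition: the nucleophilic CH terminus of the ynol ether attacks the ketene carbonyl carbon, so the methoxy-bearing alkyne carbon bonds to the former C2–H carbon of 11, and this CH/C–OMe pair persists into the quinone. Cyclobutenone 16 reopens to dienylketene 17, which closes the six-membered ring by thermal disrotatory 6π electrocyclisation (ketene carbon onto the terminal alkene carbon) and tautomerises through 18 to phenol 19; the closest known reaction type is the Danheiser benzannulation of cyclobutenones with alkynyl ethers. No stereocentre is formed, and the racemic centre of 11 is flattened on aromatisation. The step needs regiocontrol of alkyne incorporation and [2+2] rather than [4+2] chemoselectivity; both follow from the polarisation of the ynol ether against the ketene, and the irreversible aromatisation drains the reversible ring-opening equilibria. The outward-turned alkyl group keeps the chain CH2 away from the ketene and so blocks a 1,5-hydrogen shift, methoxyacetylene has no β-hydrogen and cannot fragment to a ketene at this temperature, and the carbonate/methanol treatment returns any phenol that was acylated by the vinylketene.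

Step 7
Reactants: 19 1-(3,4-dimethoxyphenyl)-3-(2-hydroxy-6-isopropoxy-4-methoxyphenyl)propan-1-one
Product: 20 1-(3,4-dimethoxyphenyl)-3-(2-isopropoxy-4,6-dimethoxyphenyl)propan-1-one
Conditions: MeI (3 equiv), K2CO3, acetone, reflux
Reagents that add atoms: iodomethane, CI
Why: Williamson O-methylation of the only free phenol, with a base too weak to enolise the aryl ketone.

Step 8
Reactants: 20 1-(3,4-dimethoxyphenyl)-3-(2-isopropoxy-4,6-dimethoxyphenyl)propan-1-one
Product: 21 1-(3,4-dimethoxyphenyl)-3-(2-hydroxy-4,6-dimethoxyphenyl)propan-1-one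
Conditions: BCl3 (3 equiv, 1 M in CH2Cl2), CH2Cl2, −78 to 0 °C; then ice-water
Reagents that add atoms: none
Why: Selective Lewis-acid dealkylation, in which BCl3 should cleave the secondary isopropyl aryl ether (chloride attack on the activated isopropyl group) much faster than aryl methyl ethers that have no ortho carbonyl group.

Step 9
Reactants: 21 1-(3,4-dimethoxyphenyl)-3-(2-hydroxy-4,6-dimethoxyphenyl)propan-1-one
Product: 22 evelynin, 3-[3-(3,4-dimethoxyphenyl)-3-oxopropyl]-2,6-dimethoxy-1,4-benzoquinone
Conditions: (KSO3)2NO (2.5 equiv), aq. KH2PO4, acetone/H2O, rt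
Reagents that add atoms: potassium nitrosodisulfonate (KSO3)2NO, [K+].[K+].[O-]S(=O)(=O)N([O])S(=O)(=O)[O-]
Why: Teuber oxidation, in which the nitroxyl radical abstracts the phenolic hydrogen, a second equivalent couples at the free para carbon between the two methoxy groups, and loss of imidodisulfonate should give the para-quinone.

**Compound list**

1 | 1,2-dimethoxybenzene (veratrole) | COc1ccccc1OC | starting material
2 | glutaric anhydride | O=C1CCCC(=O)O1 | starting material
3 | 5-(3,4-dimethoxyphenyl)-5-oxopentanoic acid | COc1ccc(cc1OC)C(=O)CCCC(=O)O | intermediate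
4 | 5-(3,4-dimethoxyphenyl)-5-oxopentanoyl chloride | COc1ccc(cc1OC)C(=O)CCCC(=O)Cl | intermediate
5 | propan-2-ol | CC(C)O | starting material
6 | trichloroethylene | ClC=C(Cl)Cl | starting material
7 | (E)-1,2-dichlorovinyl isopropyl ether | Cl/C=C(/Cl)OC(C)C | intermediate
8 | lithium isopropoxyacetylide | [Li]C#COC(C)C | intermediate
9 | isopropoxyacetylene, 2-(ethynyloxy)propane | C#COC(C)C | intermediate
10 | 6-(3,4-dimethoxyphenyl)hex-1-ene-1,6-dione (alkylketene) | O=C=CCCC(=O)c1ccc(OC)c(OC)c1 | intermediate
11 | racemic 4-[3-(3,4-dimethoxyphenyl)-3-oxopropyl]-3-isopropoxycyclobut-2-en-1-one | O=C1C=C(OC(C)C)C1CCC(=O)c1ccc(OC)c(OC)c1 | intermediate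
12 | 2-chloro-1,1-dimethoxyethane | COC(CCl)OC | starting material
13 | sodium methoxyacetylide | [Na]C#COC | intermediate
14 | methoxyacetylene | C#COC | intermediate
15 | (3Z)-7-(3,4-dimethoxyphenyl)-3-isopropoxyhepta-1,3-diene-1,7-dione (vinylketene) | O=C=C/C(OC(C)C)=C/CCC(=O)c1ccc(OC)c(OC)c1 | intermediate
16 | racemic 4-[(1Z)-5-(3,4-dimethoxyphenyl)-1-isopropoxy-5-oxopent-1-enyl]-3-methoxycyclobut-2-en-1-one | O=C1C=C(OC)C1/C(OC(C)C)=C/CCC(=O)c1ccc(OC)c(OC)c1 | intermediate
17 | (3E,5Z)-9-(3,4-dimethoxyphenyl)-5-isopropoxy-3-methoxynona-1,3,5-triene-1,9-dione (dienylketene) | O=C=C/C(OC)=C\C(OC(C)C)=C\CCC(=O)c1ccc(OC)c(OC)c1 | intermediate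
18 | racemic 6-[3-(3,4-dimethoxyphenyl)-3-oxopropyl]-5-isopropoxy-3-methoxycyclohexa-2,4-dien-1-one | O=C1C=C(OC)C=C(OC(C)C)C1CCC(=O)c1ccc(OC)c(OC)c1 | intermediate
19 | 1-(3,4-dimethoxyphenyl)-3-(2-hydroxy-6-isopropoxy-4-methoxyphenyl)propan-1-one | COc1cc(O)c(CCC(=O)c2ccc(OC)c(OC)c2)c(OC(C)C)c1 | intermediate
20 | 1-(3,4-dimethoxyphenyl)-3-(2-isopropoxy-4,6-dimethoxyphenyl)propan-1-one | COc1cc(OC)c(CCC(=O)c2ccc(OC)c(OC)c2)c(OC(C)C)c1 | intermediate
21 | 1-(3,4-dimethoxyphenyl)-3-(2-hydroxy-4,6-dimethoxyphenyl)propan-1-one | COc1cc(OC)c(CCC(=O)c2ccc(OC)c(OC)c2)c(O)c1 | intermediate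
22 | evelynin | COC1=CC(=O)C(CCC(=O)c2ccc(OC)c(OC)c2)=C(OC)C1=O | target

**Step count**

Total steps: 9. Longest linear sequence: 7 steps (1, 2, 4, 6, 7, 8, 9).

**Steps most likely to fail**

Step 6. Electrocyclic opening of the vinylogous-ester cyclobutenone may be slower than thermal oligomerisation of methoxyacetylene, and the keto phenol formed may be acylated by unconsumed vinylketene or may cyclodehydrate on long heating. The fallback gives up the ring construction, sets out from 1 and comes back at 21. Friedel–Crafts acetylation of 1 (acetyl chloride, AlCl3, CH2Cl2) gives 3,4-dimethoxyacetophenone F1. Claisen–Schmidt condensation of F1 with commercial 2-hydroxy-4,6-dimethoxybenzaldehyde (KOH, EtOH) gives (E)-1-(3,4-dimethoxyphenyl)-3-(2-hydroxy-4,6-dimethoxyphenyl)prop-2-en-1-one F2. Hydrogenation of the alkene of F2 (H2, Pd/C, EtOAc) gives 21, which enters step 9.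

Step 4. The alkylketene may dimerise, or be captured by the enol form of its own aryl ketone (enol lactone formation), before it meets the ynol ether. The fallback introduces the aryl ketone only after the arene is built; it sets out from 9 and comes back at 20. Commercial methyl 5-chloro-5-oxopentanoate and Et3N give methyl 5-oxopent-4-enoate (ester ketene) F3, which 9 traps as racemic methyl 3-(2-isopropoxy-4-oxocyclobut-2-en-1-yl)propanoate F4. Heating F4 with 14 as in step 6 should run through the ester vinylketene F5, the ester alkenylcyclobutenone F6, the ester dienylketene F7 and the ester cyclohexadienone F8 to methyl 3-(2-hydroxy-6-isopropoxy-4-methoxyphenyl)propanoate F9; the carbonate/methanol treatment keeps this hydroxy ester open-chain. MeI/K2CO3 gives methyl 3-(2-isopropoxy-4,6-dimethoxyphenyl)propanoate F10. MeNH(OMe)·HCl with i-PrMgCl gives 3-(2-isopropoxy-4,6-dimethoxyphenyl)-N-methoxy-N-methylpropanamide F11. Commercial (3,4-dimethoxyphenyl)magnesium bromide converts F11 into 20.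

Step 8. Methyl ethers on either ring may be lost alongside the isopropyl group, or the liberated keto phenol may cyclodehydrate under the acidic conditions. The fallback moves the dealkylation to the quinone stage; it sets out from 19 and comes back at 22. Oxidation of 19 with (KSO3)2NO at its free para position gives 2-[3-(3,4-dimethoxyphenyl)-3-oxopropyl]-3-isopropoxy-5-methoxy-1,4-benzoquinone F12. The isopropoxy group of F12, now part of a vinylogous ester, is exchanged for methoxy by conjugate addition–elimination (cat. NaOMe, MeOH, 0 °C) to give 22.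

**Further compounds**

F1 | step 6 | 3,4-dimethoxyacetophenone | CC(=O)c1ccc(OC)c(OC)c1
F2 | step 6 | (E)-1-(3,4-dimethoxyphenyl)-3-(2-hydroxy-4,6-dimethoxyphenyl)prop-2-en-1-one | COc1cc(OC)c(/C=C/C(=O)c2ccc(OC)c(OC)c2)c(O)c1
F3 | step 4 | methyl 5-oxopent-4-enoate (ester ketene) | COC(=O)CCC=C=O
F4 | step 4 | racemic methyl 3-(2-isopropoxy-4-oxocyclobut-2-en-1-yl)propanoate | COC(=O)CCC1C(OC(C)C)=CC1=O
F5 | step 4 | methyl (4Z)-5-isopropoxy-7-oxohepta-4,6-dienoate (ester vinylketene) | O=C=C/C(OC(C)C)=C/CCC(=O)OC
F6 | step 4 | racemic methyl (4Z)-5-isopropoxy-5-(2-methoxy-4-oxocyclobut-2-en-1-yl)pent-4-enoate (ester alkenylcyclobutenone) | O=C1C=C(OC)C1/C(OC(C)C)=C/CCC(=O)OC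
F7 | step 4 | methyl (4Z,6E)-5-isopropoxy-7-methoxy-9-oxonona-4,6,8-trienoate (ester dienylketene) | O=C=C/C(OC)=C\C(OC(C)C)=C\CCC(=O)OC
F8 | step 4 | racemic methyl 3-(2-isopropoxy-4-methoxy-6-oxocyclohexa-2,4-dien-1-yl)propanoate (ester cyclohexadienone) | O=C1C=C(OC)C=C(OC(C)C)C1CCC(=O)OC
F9 | step 4 | methyl 3-(2-hydroxy-6-isopropoxy-4-methoxyphenyl)propanoate | COC(=O)CCc1c(O)cc(OC)cc1OC(C)C
F10 | step 4 | methyl 3-(2-isopropoxy-4,6-dimethoxyphenyl)propanoate | COC(=O)CCc1c(OC)cc(OC)cc1OC(C)C
F11 | step 4 | 3-(2-isopropoxy-4,6-dimethoxyphenyl)-N-methoxy-N-methylpropanamide | CON(C)C(=O)CCc1c(OC)cc(OC)cc1OC(C)C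
F12 | step 8 | 2-[3-(3,4-dimethoxyphenyl)-3-oxopropyl]-3-isopropoxy-5-methoxy-1,4-benzoquinone | COC1=CC(=O)C(CCC(=O)c2ccc(OC)c(OC)c2)=C(OC(C)C)C1=O
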